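Compare the two earlier runs: midnight was charged with 4.00 times the substrate of winter, yet both read 12.7% of the charge at 3.00 h.

| setting | winter | midnight | flask |
|---|---|---|---|
| substrate | 0.25 M | 1 M | 0.50 M |
| remark | run made earlier | run made earlier |  |
| time |  |  | 20 h |

- winter (time / h: target / %): 3.00: 12.7; 4.00: 15.3; 5.00: 17.1; 6.00: 18.4; 8.00: 21.0; 10.0: 20.5; 12.0: 20.4
- midnight (time / h: target / %): 3.00: 12.7; 4.00: 14.2; 5.00: 17.6; 6.00: 18.9; 8.00: 20.2; 10.0: 20.9; 12.0: 20.5

(each reading ± 0.5 percentage points)

- amounts and yields of target count crystals too
- given per volume of solution although it is solid: crystals
- the earlier runs were read with a standard deviation of 0.5 percentage points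
- what may be going on: substrate <-> target; substrate <-> isomer of the product; substrate <-> third isomer; substrate <-> dormant form; crystals <-> target

- time up to 20 h at which target stands highest
- the amount of target, in percent of the substrate charged, at that time

Read that overlap as the mark of first-order steps: such a step removes a set fraction of what is present per unit time, so where every step is first order the fraction of the charge at a given time does not depend on the charge. Put the flask, whose charge lies between the two, on the same curve.

Treat target as a step response. Average the readings at 10.0 h and 12.0 h for a plateau of 20.6% of the charge. Then take the gap left at 3.00 h and obtain 3.12 h: this is one turnover, the time in which the gap to the plateau shrinks by a factor e. Count turnovers as time over this constant.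

After 3 turnovers the gap is 1 percentage point, after 4 it is 0.38 points, against a scatter of 0.5 points. From 10.0 h to 12.0 h the readings fall by 0.1 points in winter and 0.4 points in midnight, but the possible steps include other exits from substrate, so commit for the flask to a top between 9.36 h and 12.5 h, near the plateau.

The forecast gave 10 h and 20.8%, “a broad maximum near 10 h”. The flask gives 21.0% at 11.0 h.

    substrate ⇌ target (K = 1.06, k = 0.00100 min⁻¹)
    substrate ⇌ isomer of the product (K = 2.60, k = 4.86 × 10⁻⁴ min⁻¹)
    substrate ⇌ third isomer (K = 55.4, k = 0.00143 min⁻¹)
    substrate ⇌ dormant form (K = 1.20, k = 7.03 × 10⁻⁵ min⁻¹)
    crystals ⇌ target, rate k5*(cs5 - [target]) while solid is left; crystals form when [target] > cs5 (solubility = 0.380 M, k = 0.0557 min⁻¹)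

The flask tops after 3.53 turnovers, and read at 5.0 h, which is 1.60 turnovers, it holds 17.2% of the charge against 16.5% from the step response. Taken forward alone, substrate turns into third isomer 1.4 times as fast as into target, a selectivity factor that stands for forward half-lives of 8.1 h and 12 h. At 20.0 h the flask holds 53.3% of its charge as third isomer and 18.2% as target.

The readings were computed on assumed constants; noise was put on by code.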